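**Assumption:** the stereodescriptors are taken exactly as written, (4R,5R,6S,7R,8R,10S) in germacrane numbering; this makes the 5,10-ether the trans-bridged (inside–outside) 11-oxabicyclo[4.4.1]undecene, and the route is built for that isomer.

Numbering used below: C1 ring ketone, C2=C3, C4 (bears C15H2OH), C5 and C10 ether carbons, C6 lactone CH–O, C7 ring fusion, C8 angelate carbon, C9 CH2, C11–C13 α-methylene lactone, C14 methyl. Abbreviations: TBS = tert-butyldimethylsilyl, TBDPS = tert-butyldiphenylsilyl, Bz = benzoyl.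

## Retrosynthetic overview

1. Target ⇐ desilylation/lactonisation and angeloylation of the bicyclic hydroxy acrylate 26.
2. Ring B last: C7–C8 by intramolecular Barbier allylation of aldehyde 24, the allylindium acting as a β-carbanion (homoenolate) equivalent of the acrylate (key step); the acrylate arm comes from cross-metathesis.
3. Ring A first: C1–C10 by SmI2 ketyl addition to a β-alkoxyvinyl sulfone, which sets quaternary C10; the sulfone then becomes the C14 methyl and IBX gives the enone.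
4. Acyclic C4–C6 triad: organocatalytic α-hydroxymethylation (C4) and iridium-catalysed anti-benzoyloxyallylation (C5, C6); C8–C10 and C14 come from an alkynyl sulfone.
5. Ring order: oxepenone ring A → trans-bridged oxepane ring B → γ-lactone.

## Route

Step 1
Reactants: 1 cyclopentene
Product: 4 5,5-dimethoxypentanal, via hydroperoxide aldehyde 2 (not isolated), via hydroperoxy acetal 3 (not isolated)
Conditions: O3, MeOH/CH2Cl2, −78 °C; TsOH (cat.), rt; NaHCO3; Me2S, rt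
Reagents that add atoms: ozone [O-][O+]=O; methanol CO
Why: Schreiber unsymmetrical ozonolysis, in which methanol traps the Criegee intermediate as a methoxy hydroperoxide, acid acetalises the free aldehyde end, and dimethyl sulfide then reduces the hydroperoxide end to the aldehyde; no stereocentre is formed.

Step 2
Reactants: 4 5,5-dimethoxypentanal
Product: 5 (2R)-2-(hydroxymethyl)-5,5-dimethoxypentanal
Conditions: aq. CH2O, (S)-α,α-diphenylprolinol trimethylsilyl ether (10 mol %), pH 7 phosphate buffer, toluene, rt; used crude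
Reagents that add atoms: formaldehyde C=O
Why: Enamine-catalysed α-hydroxymethylation (organocatalytic cross-aldol with formaldehyde), in which the diarylsilyloxymethyl group shields one enamine face and sets C4 as R (catalyst antipode assigned by analogy with related enamine additions).

Step 3
Reactants: 5 (2R)-2-(hydroxymethyl)-5,5-dimethoxypentanal
Product: 6 (2R)-2-(TBDPS-oxymethyl)-5,5-dimethoxypentanal
Conditions: TBDPSCl, imidazole, CH2Cl2, 0 °C
Reagents that add atoms: tert-butyl(chloro)diphenylsilane CC(C)(C)[Si](Cl)(c1ccccc1)c1ccccc1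
Why: Standard silylation of the primary alcohol under mild conditions that leave the epimerisable α-stereocentre untouched.

Step 4
Reactants: 7 acrolein; 8 benzoic anhydride
Product: 9 prop-2-ene-1,1-diyl dibenzoate
Conditions: H2SO4 (cat.), neat, 0 °C → rt
Reagents that add atoms: none
Why: Acid-catalysed acylal formation from an aldehyde and an anhydride gives the allyl donor for step 5.

Step 5
Reactants: 6 (2R)-2-(TBDPS-oxymethyl)-5,5-dimethoxypentanal; 9 prop-2-ene-1,1-diyl dibenzoate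
Product: 10 (3S,4R,5R)-5-(TBDPS-oxymethyl)-4-hydroxy-8,8-dimethoxyoct-1-en-3-yl benzoate
Conditions: [Ir(cod)Cl]2 (2.5 mol %), (S)-SEGPHOS (5 mol %), 4-cyano-3-nitrobenzoic acid (10 mol %), K3PO4 (10 mol %), i-PrOH, THF, 60 °C
Reagents that add atoms: none
Why: Iridium-catalysed transfer-hydrogenative anti-(α-benzoyloxy)allylation (Krische type), in which the (E)-benzoyloxyallyl iridium adds through a closed chair to give the anti C5–OH/C6–OBz pair; the ligand antipode that delivers 5R,6S is used ((S) is written by analogy) and overrides the weak bias of C4.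

Step 6
Reactants: 11 tert-butyl(but-3-yn-1-yloxy)dimethylsilane
Product: 13 tert-butyldimethyl{[4-(phenylsulfonyl)but-3-yn-1-yl]oxy}silane, via acetylide 12 (not isolated)
Conditions: n-BuLi, THF, −78 °C; PhSO2F, −78 °C → rt
Reagents that add atoms: benzenesulfonyl fluoride O=S(=O)(F)c1ccccc1
Why: Sulfonylation of a lithium acetylide with a sulfonyl fluoride (attack at sulfur, fluoride leaving) gives the alkynyl sulfone that will supply C8, C9, C10 and C14.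

Step 7
Reactants: 10 (3S,4R,5R)-5-(TBDPS-oxymethyl)-4-hydroxy-8,8-dimethoxyoct-1-en-3-yl benzoate; 13 tert-butyldimethyl{[4-(phenylsulfonyl)but-3-yn-1-yl]oxy}silane
Product: 14 (3S,4R,5R)-4-{[(1E)-4-(TBS-oxy)-1-(phenylsulfonyl)but-1-en-2-yl]oxy}-5-(TBDPS-oxymethyl)-8,8-dimethoxyoct-1-en-3-yl benzoate
Conditions: PMe3 (20 mol %), CH2Cl2, 0 °C → rt
Reagents that add atoms: none
Why: Phosphine-catalysed oxa-Michael addition of the C5 hydroxyl to the alkynyl sulfone gives the thermodynamic (E)-β-alkoxyvinyl sulfone without touching the stereocentres; low temperature and short time limit 1,2-benzoate migration.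

Step 8
Reactants: 14 (3S,4R,5R)-4-{[(1E)-4-(TBS-oxy)-1-(phenylsulfonyl)but-1-en-2-yl]oxy}-5-(TBDPS-oxymethyl)-8,8-dimethoxyoct-1-en-3-yl benzoate
Product: 15 (3S,4R,5R)-4-{[(1E)-4-(TBS-oxy)-1-(phenylsulfonyl)but-1-en-2-yl]oxy}-5-(TBDPS-oxymethyl)-8-oxooct-1-en-3-yl benzoate
Conditions: LiBF4, MeCN/H2O (50:1), rt
Reagents that add atoms: water O
Why: Chemoselective acetal hydrolysis frees the C1 aldehyde, while the vinylogous sulfonate enol ether, the benzoate and both silyl ethers survive the mild Lewis acid.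

Step 9
Reactants: 15 (3S,4R,5R)-4-{[(1E)-4-(TBS-oxy)-1-(phenylsulfonyl)but-1-en-2-yl]oxy}-5-(TBDPS-oxymethyl)-8-oxooct-1-en-3-yl benzoate
Product: 16 (1S)-1-[(2R,3R,6S,7S)-7-[2-(TBS-oxy)ethyl]-3-(TBDPS-oxymethyl)-6-hydroxy-7-[(phenylsulfonyl)methyl]oxepan-2-yl]prop-2-en-1-yl benzoate
Conditions: SmI2 (3 equiv), MeOH (3 equiv), THF, 0 °C → rt
Reagents that add atoms: none
Why: Nakata-type reductive ketyl–olefin cyclisation, in which the C1 ketyl (a polarity-reversed carbonyl carbon) adds 7-exo to the β-carbon of the alkoxyvinyl sulfone through a chelated chair-like transition state; the sulfonylmethyl arm sits equatorial, cis to the C5 side chain, which fixes C10 with the future methyl cis to C6 (the C1 carbinol centre is erased in step 12).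

Step 10
Reactants: 16 (1S)-1-[(2R,3R,6S,7S)-7-[2-(TBS-oxy)ethyl]-3-(TBDPS-oxymethyl)-6-hydroxy-7-[(phenylsulfonyl)methyl]oxepan-2-yl]prop-2-en-1-yl benzoate
Product: 17 (2S,3S,6R,7R)-2-[2-(TBS-oxy)ethyl]-6-(TBDPS-oxymethyl)-7-[(1S)-1-hydroxyprop-2-en-1-yl]-2-methyloxepan-3-ol
Conditions: Mg turnings, MeOH, rt → 40 °C
Reagents that add atoms: none
Why: Dissolving-metal desulfonylation turns the sulfonylmethyl arm into the C14 methyl (protonation by methanol outruns β-alkoxide loss), and the magnesium methoxide formed removes the benzoate by transesterification; no stereocentre is affected.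

Step 11
Reactants: 17 (2S,3S,6R,7R)-2-[2-(TBS-oxy)ethyl]-6-(TBDPS-oxymethyl)-7-[(1S)-1-hydroxyprop-2-en-1-yl]-2-methyloxepan-3-ol
Product: 18 (2S,3S,6R,7R)-2-[2-(TBS-oxy)ethyl]-6-(TBDPS-oxymethyl)-7-[(1S)-1-(TBS-oxy)prop-2-en-1-yl]-2-methyloxepan-3-ol
Conditions: TBSCl (1.1 equiv), imidazole, DMF, 0 °C
Reagents that add atoms: tert-butyl(chloro)dimethylsilane CC(C)(C)[Si](C)(C)Cl
Why: Site-selective silylation, in which the allylic C6 hydroxyl reacts while the neopentyl-type C1 carbinol next to quaternary C10 stays free.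

Step 12
Reactants: 18 (2S,3S,6R,7R)-2-[2-(TBS-oxy)ethyl]-6-(TBDPS-oxymethyl)-7-[(1S)-1-(TBS-oxy)prop-2-en-1-yl]-2-methyloxepan-3-ol
Product: 20 (2S,6R,7R)-2-[2-(TBS-oxy)ethyl]-6-(TBDPS-oxymethyl)-7-[(1S)-1-(TBS-oxy)prop-2-en-1-yl]-2-methyl-6,7-dihydrooxepin-3(2H)-one, via ketone 19 (not isolated)
Conditions: IBX (3.5 equiv), DMSO/fluorobenzene, 70 °C
Reagents that add atoms: none
Why: Nicolaou IBX oxidation–dehydrogenation (alcohol → ketone → enone); enolisation is possible only toward C2 because C10 is quaternary, so the C2=C3 bond forms regiospecifically and is cis by ring size.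

Step 13
Reactants: 20 (2S,6R,7R)-2-[2-(TBS-oxy)ethyl]-6-(TBDPS-oxymethyl)-7-[(1S)-1-(TBS-oxy)prop-2-en-1-yl]-2-methyl-6,7-dihydrooxepin-3(2H)-one
Product: 21 (2S,6R,7R)-2-(2-hydroxyethyl)-6-(TBDPS-oxymethyl)-7-[(1S)-1-(TBS-oxy)prop-2-en-1-yl]-2-methyl-6,7-dihydrooxepin-3(2H)-one
Conditions: HF·pyridine, pyridine, THF, 0 °C
Reagents that add atoms: none
Why: Selective desilylation, since buffered fluoride removes the primary TBS ether much faster than the secondary allylic TBS ether or the TBDPS ether.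

Step 14
Reactants: 21 (2S,6R,7R)-2-(2-hydroxyethyl)-6-(TBDPS-oxymethyl)-7-[(1S)-1-(TBS-oxy)prop-2-en-1-yl]-2-methyl-6,7-dihydrooxepin-3(2H)-one
Product: 22 2-[(2S,6R,7R)-6-(TBDPS-oxymethyl)-7-[(1S)-1-(TBS-oxy)prop-2-en-1-yl]-2-methyl-3-oxo-2,3,6,7-tetrahydrooxepin-2-yl]acetaldehyde
Conditions: Dess–Martin periodinane, CH2Cl2, 0 °C → rt
Reagents that add atoms: none
Why: Neutral Dess–Martin oxidation gives the base-sensitive β-alkoxy aldehyde (C8) without retro-oxa-Michael opening or epimerisation.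

Step 15
Reactants: 22 2-[(2S,6R,7R)-6-(TBDPS-oxymethyl)-7-[(1S)-1-(TBS-oxy)prop-2-en-1-yl]-2-methyl-3-oxo-2,3,6,7-tetrahydrooxepin-2-yl]acetaldehyde; 23 tert-butyl 2-(bromomethyl)prop-2-enoate
Product: 24 tert-butyl (2Z,4S)-2-(bromomethyl)-4-(TBS-oxy)-4-[(2R,3R,7S)-3-(TBDPS-oxymethyl)-7-methyl-6-oxo-7-(2-oxoethyl)-2,3,6,7-tetrahydrooxepin-2-yl]but-2-enoate
Conditions: 23 (10 equiv), second-generation Hoveyda–Grubbs catalyst (10 mol %), CH2Cl2, 40 °C
Reagents that add atoms: none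
Why: Olefin cross-metathesis of the terminal vinyl group with the 1,1-disubstituted acrylate gives the trisubstituted enoate with C6 trans to the ester (the thermodynamic isomer, Z by CIP) and releases ethene; the endocyclic enone is inert.

Step 16
Reactants: 24 tert-butyl (2Z,4S)-2-(bromomethyl)-4-(TBS-oxy)-4-[(2R,3R,7S)-3-(TBDPS-oxymethyl)-7-methyl-6-oxo-7-(2-oxoethyl)-2,3,6,7-tetrahydrooxepin-2-yl]but-2-enoate
Product: 26 tert-butyl 2-[(1S,5R,6R,7S,8R,9R)-7-(TBS-oxy)-5-(TBDPS-oxymethyl)-9-hydroxy-1-methyl-2-oxo-11-oxabicyclo[4.4.1]undec-3-en-8-yl]prop-2-enoate, via allylindium 25 (not isolated)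
Conditions: In powder, THF/H2O (1:1), rt, 0.003 M
Reagents that add atoms: none
Why: Key intramolecular Barbier allylation, in which the allylindium (a β-carbanion, i.e. homoenolate, equivalent of the acrylate) attacks the C8 aldehyde through C7 in a metal-bridged chair; allylic 1,3-strain keeps H6 in the alkene plane so the tethered aldehyde adds anti to the C6 silyloxy group (C7 = R), the (Z)-allyl geometry gives the syn adduct (C8 = R), and the trans-bridged ring B closes.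

Step 17
Reactants: 26 tert-butyl 2-[(1S,5R,6R,7S,8R,9R)-7-(TBS-oxy)-5-(TBDPS-oxymethyl)-9-hydroxy-1-methyl-2-oxo-11-oxabicyclo[4.4.1]undec-3-en-8-yl]prop-2-enoate; 27 angelic acid
Product: 29 tert-butyl 2-[(1S,5R,6R,7S,8R,9R)-7-(TBS-oxy)-5-(TBDPS-oxymethyl)-1-methyl-9-[(2Z)-2-methylbut-2-enoyloxy]-2-oxo-11-oxabicyclo[4.4.1]undec-3-en-8-yl]prop-2-enoate, via mixed anhydride 28 (not isolated)
Conditions: 27, 2,4,6-trichlorobenzoyl chloride, Et3N, toluene, rt; then 26, 75 °C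
Reagents that add atoms: none
Why: Yamaguchi-type acylation through the mixed anhydride without DMAP, conditions that transfer the angeloyl group without Z→E isomerisation; C8 is acylated with retention and is the only free hydroxyl.

Step 18
Reactants: 29 tert-butyl 2-[(1S,5R,6R,7S,8R,9R)-7-(TBS-oxy)-5-(TBDPS-oxymethyl)-1-methyl-9-[(2Z)-2-methylbut-2-enoyloxy]-2-oxo-11-oxabicyclo[4.4.1]undec-3-en-8-yl]prop-2-enoate
Product: 32 target lactone CNP0274187.1, via diol ester 30 (not isolated), via hydroxy acid 31 (not isolated)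
Conditions: HF·pyridine, THF, 0 °C → rt; then TFA, CH2Cl2, 0 °C
Reagents that add atoms: none
Why: Global desilylation frees the C6 and C15 hydroxyls, and acid then cleaves the tert-butyl ester and drives γ-lactonisation onto C6–OH (the only hydroxyl that can close a five-membered ring), giving the trans-fused α-methylene lactone with no stereocentre touched.

## Compound list

1 | cyclopentene | C1=CCCC1 | starting material
2 | 5-hydroperoxy-5-methoxypentanal | COC(OO)CCCC=O | intermediate (not isolated)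
3 | 1-hydroperoxy-1,5,5-trimethoxypentane | COC(OO)CCCC(OC)OC | intermediate (not isolated)
4 | 5,5-dimethoxypentanal | COC(OC)CCCC=O | intermediate
5 | (2R)-2-(hydroxymethyl)-5,5-dimethoxypentanal | COC(OC)CC[C@@H](C=O)CO | intermediate
6 | (2R)-2-(TBDPS-oxymethyl)-5,5-dimethoxypentanal | COC(OC)CC[C@@H](C=O)CO[Si](c1ccccc1)(c1ccccc1)C(C)(C)C | intermediate
7 | acrolein (prop-2-enal) | C=CC=O | starting material
8 | benzoic anhydride | O=C(OC(=O)c1ccccc1)c1ccccc1 | starting material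
9 | prop-2-ene-1,1-diyl dibenzoate | C=CC(OC(=O)c1ccccc1)OC(=O)c1ccccc1 | intermediate
10 | (3S,4R,5R)-5-(TBDPS-oxymethyl)-4-hydroxy-8,8-dimethoxyoct-1-en-3-yl benzoate | COC(OC)CC[C@H](CO[Si](c1ccccc1)(c1ccccc1)C(C)(C)C)[C@@H](O)[C@@H](OC(=O)c1ccccc1)C=C | intermediate
11 | tert-butyl(but-3-yn-1-yloxy)dimethylsilane | C#CCCO[Si](C)(C)C(C)(C)C | starting material
12 | lithium 4-(TBS-oxy)but-1-yn-1-ide | [Li]C#CCCO[Si](C)(C)C(C)(C)C | intermediate (not isolated)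
13 | tert-butyldimethyl{[4-(phenylsulfonyl)but-3-yn-1-yl]oxy}silane | CC(C)(C)[Si](C)(C)OCCC#CS(=O)(=O)c1ccccc1 | intermediate
14 | (3S,4R,5R)-4-{[(1E)-4-(TBS-oxy)-1-(phenylsulfonyl)but-1-en-2-yl]oxy}-5-(TBDPS-oxymethyl)-8,8-dimethoxyoct-1-en-3-yl benzoate | COC(OC)CC[C@H](CO[Si](c1ccccc1)(c1ccccc1)C(C)(C)C)[C@@H](O/C(CCO[Si](C)(C)C(C)(C)C)=C/S(=O)(=O)c1ccccc1)[C@@H](OC(=O)c1ccccc1)C=C | intermediate
15 | (3S,4R,5R)-4-{[(1E)-4-(TBS-oxy)-1-(phenylsulfonyl)but-1-en-2-yl]oxy}-5-(TBDPS-oxymethyl)-8-oxooct-1-en-3-yl benzoate | O=CCC[C@H](CO[Si](c1ccccc1)(c1ccccc1)C(C)(C)C)[C@@H](O/C(CCO[Si](C)(C)C(C)(C)C)=C/S(=O)(=O)c1ccccc1)[C@@H](OC(=O)c1ccccc1)C=C | intermediate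
16 | (1S)-1-[(2R,3R,6S,7S)-7-[2-(TBS-oxy)ethyl]-3-(TBDPS-oxymethyl)-6-hydroxy-7-[(phenylsulfonyl)methyl]oxepan-2-yl]prop-2-en-1-yl benzoate | CC(C)(C)[Si](C)(C)OCC[C@]1(CS(=O)(=O)c2ccccc2)O[C@@H]([C@@H](OC(=O)c2ccccc2)C=C)[C@@H](CO[Si](c2ccccc2)(c2ccccc2)C(C)(C)C)CC[C@@H]1O | intermediate
17 | (2S,3S,6R,7R)-2-[2-(TBS-oxy)ethyl]-6-(TBDPS-oxymethyl)-7-[(1S)-1-hydroxyprop-2-en-1-yl]-2-methyloxepan-3-ol | CC(C)(C)[Si](C)(C)OCC[C@]1(C)O[C@@H]([C@@H](O)C=C)[C@@H](CO[Si](c2ccccc2)(c2ccccc2)C(C)(C)C)CC[C@@H]1O | intermediate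
18 | (2S,3S,6R,7R)-2-[2-(TBS-oxy)ethyl]-6-(TBDPS-oxymethyl)-7-[(1S)-1-(TBS-oxy)prop-2-en-1-yl]-2-methyloxepan-3-ol | CC(C)(C)[Si](C)(C)OCC[C@]1(C)O[C@@H]([C@@H](O[Si](C)(C)C(C)(C)C)C=C)[C@@H](CO[Si](c2ccccc2)(c2ccccc2)C(C)(C)C)CC[C@@H]1O | intermediate
19 | (2S,6R,7R)-2-[2-(TBS-oxy)ethyl]-6-(TBDPS-oxymethyl)-7-[(1S)-1-(TBS-oxy)prop-2-en-1-yl]-2-methyloxepan-3-one | CC(C)(C)[Si](C)(C)OCC[C@]1(C)O[C@@H]([C@@H](O[Si](C)(C)C(C)(C)C)C=C)[C@@H](CO[Si](c2ccccc2)(c2ccccc2)C(C)(C)C)CCC1=O | intermediate (not isolated)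
20 | (2S,6R,7R)-2-[2-(TBS-oxy)ethyl]-6-(TBDPS-oxymethyl)-7-[(1S)-1-(TBS-oxy)prop-2-en-1-yl]-2-methyl-6,7-dihydrooxepin-3(2H)-one | CC(C)(C)[Si](C)(C)OCC[C@]1(C)O[C@@H]([C@@H](O[Si](C)(C)C(C)(C)C)C=C)[C@@H](CO[Si](c2ccccc2)(c2ccccc2)C(C)(C)C)C=CC1=O | intermediate
21 | (2S,6R,7R)-2-(2-hydroxyethyl)-6-(TBDPS-oxymethyl)-7-[(1S)-1-(TBS-oxy)prop-2-en-1-yl]-2-methyl-6,7-dihydrooxepin-3(2H)-one | OCC[C@]1(C)O[C@@H]([C@@H](O[Si](C)(C)C(C)(C)C)C=C)[C@@H](CO[Si](c2ccccc2)(c2ccccc2)C(C)(C)C)C=CC1=O | intermediate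
22 | 2-[(2S,6R,7R)-6-(TBDPS-oxymethyl)-7-[(1S)-1-(TBS-oxy)prop-2-en-1-yl]-2-methyl-3-oxo-2,3,6,7-tetrahydrooxepin-2-yl]acetaldehyde | O=CC[C@]1(C)O[C@@H]([C@@H](O[Si](C)(C)C(C)(C)C)C=C)[C@@H](CO[Si](c2ccccc2)(c2ccccc2)C(C)(C)C)C=CC1=O | intermediate
23 | tert-butyl 2-(bromomethyl)prop-2-enoate | C=C(CBr)C(=O)OC(C)(C)C | starting material
24 | tert-butyl (2Z,4S)-2-(bromomethyl)-4-(TBS-oxy)-4-[(2R,3R,7S)-3-(TBDPS-oxymethyl)-7-methyl-6-oxo-7-(2-oxoethyl)-2,3,6,7-tetrahydrooxepin-2-yl]but-2-enoate | O=CC[C@]1(C)O[C@@H]([C@@H](O[Si](C)(C)C(C)(C)C)/C=C(\CBr)C(=O)OC(C)(C)C)[C@@H](CO[Si](c2ccccc2)(c2ccccc2)C(C)(C)C)C=CC1=O | intermediate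
25 | allylindium from 24 (bromine replaced by monovalent indium) | O=CC[C@]1(C)O[C@@H]([C@@H](O[Si](C)(C)C(C)(C)C)/C=C(\C[In])C(=O)OC(C)(C)C)[C@@H](CO[Si](c2ccccc2)(c2ccccc2)C(C)(C)C)C=CC1=O | intermediate (not isolated)
26 | tert-butyl 2-[(1S,5R,6R,7S,8R,9R)-7-(TBS-oxy)-5-(TBDPS-oxymethyl)-9-hydroxy-1-methyl-2-oxo-11-oxabicyclo[4.4.1]undec-3-en-8-yl]prop-2-enoate | C=C(C(=O)OC(C)(C)C)[C@@H]1[C@H](O)C[C@]2(C)O[C@@H]([C@H]1O[Si](C)(C)C(C)(C)C)[C@@H](CO[Si](c1ccccc1)(c1ccccc1)C(C)(C)C)C=CC2=O | intermediate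
27 | angelic acid, (2Z)-2-methylbut-2-enoic acid | OC(=O)/C(C)=C\C | starting material
28 | (2Z)-2-methylbut-2-enoic 2,4,6-trichlorobenzoic anhydride | O=C(OC(=O)c1c(Cl)cc(Cl)cc1Cl)/C(C)=C\C | intermediate (not isolated)
29 | tert-butyl 2-[(1S,5R,6R,7S,8R,9R)-7-(TBS-oxy)-5-(TBDPS-oxymethyl)-1-methyl-9-[(2Z)-2-methylbut-2-enoyloxy]-2-oxo-11-oxabicyclo[4.4.1]undec-3-en-8-yl]prop-2-enoate | C=C(C(=O)OC(C)(C)C)[C@@H]1[C@H](OC(=O)/C(C)=C\C)C[C@]2(C)O[C@@H]([C@H]1O[Si](C)(C)C(C)(C)C)[C@@H](CO[Si](c1ccccc1)(c1ccccc1)C(C)(C)C)C=CC2=O | intermediate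
30 | desilylated tert-butyl ester of 29 (free C6–OH and C15–OH, stereocentres as in 29) | C=C(C(=O)OC(C)(C)C)[C@@H]1[C@H](OC(=O)/C(C)=C\C)C[C@]2(C)O[C@@H]([C@H]1O)[C@@H](CO)C=CC2=O | intermediate (not isolated)
31 | seco hydroxy acid of the target (free C12 acid, C6–OH and C15–OH) | C=C(C(=O)O)[C@@H]1[C@H](OC(=O)/C(C)=C\C)C[C@]2(C)O[C@@H]([C@H]1O)[C@@H](CO)C=CC2=O | intermediate (not isolated)
32 | CNP0274187.1, (4R,5R,6S,7R,8R,10S)-8-angeloyloxy-15-hydroxy-1-oxo-5,10-epoxygermacra-2,11(13)-dien-12,6-olide | C=C1C(=O)O[C@@H]2[C@@H]3O[C@@](C)(C[C@@H](OC(=O)/C(C)=C\C)[C@@H]12)C(=O)C=C[C@@H]3CO | target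

## Step count and risks

Total steps: 18. Longest linear sequence: 16 (steps 1–3, 5, 7–18); steps 4 and 6 are one-step branches.

**Step 9 (ketyl cyclisation onto the trisubstituted vinyl sulfone).** The attack creates a quaternary centre in a seven-membered ring, and the C10 configuration rests on the chelated chair model. The fallback sets out from 15 and returns at 16. Pinnick oxidation (NaClO2, NaH2PO4, 2-methyl-2-butene) gives the carboxylic acid F1, and PhSeSePh/PBu3 converts it into the Se-phenyl selenoester F2. An acyl-radical 7-exo cyclisation ((Me3Si)3SiH, Et3B, air) then closes the ring to the oxepan-3-one F3, and NaBH4 reduces this to carbinol 16. Either C1 epimer serves, because that centre is erased in step 12.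

**Step 15 (cross-metathesis of a hindered allylic silyl ether with a 1,1-disubstituted bromomethyl acrylate).** This may stall or homodimerise. The fallback sets out from 20 and returns at 24. Selective ozonolysis of the vinyl group (O3, then PPh3) gives the α-silyloxy aldehyde F4. A Baylis–Hillman reaction with tert-butyl acrylate (DABCO) gives the allylic alcohol F5, and NBS/Me2S converts this by allylic transposition into the (Z)-allylic bromide F6. CSA in MeOH removes the primary TBS group to give the primary alcohol F7, and Dess–Martin oxidation gives 24.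

**Step 16 (key Barbier closure of the trans-bridged ring B).** Strain may favour oligomers, and the C8 configuration depends on the (Z)-allyl chair. The fallback sets out from 24 and returns at 26. It replaces the reductive metal allylation by an allylboration: Pd2(dba)3-catalysed borylation with bis(pinacolato)diboron (DMSO, 50 °C) converts the allylic bromide into the allylboronate F8. This cyclises through a tight boron chair (Z → syn) to the cyclic borate ester F9, and work-up with aqueous triethanolamine releases 26.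

Further compounds
F1 | step 9 | (4R,5R,6S)-6-(benzoyloxy)-5-{[(1E)-4-(TBS-oxy)-1-(phenylsulfonyl)but-1-en-2-yl]oxy}-4-(TBDPS-oxymethyl)oct-7-enoic acid | OC(=O)CC[C@H](CO[Si](c1ccccc1)(c1ccccc1)C(C)(C)C)[C@@H](O/C(CCO[Si](C)(C)C(C)(C)C)=C/S(=O)(=O)c1ccccc1)[C@@H](OC(=O)c1ccccc1)C=C
F2 | step 9 | Se-phenyl (4R,5R,6S)-6-(benzoyloxy)-5-{[(1E)-4-(TBS-oxy)-1-(phenylsulfonyl)but-1-en-2-yl]oxy}-4-(TBDPS-oxymethyl)oct-7-eneselenoate | O=C([Se]c1ccccc1)CC[C@H](CO[Si](c1ccccc1)(c1ccccc1)C(C)(C)C)[C@@H](O/C(CCO[Si](C)(C)C(C)(C)C)=C/S(=O)(=O)c1ccccc1)[C@@H](OC(=O)c1ccccc1)C=C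
F3 | step 9 | (1S)-1-[(2R,3R,7S)-7-[2-(TBS-oxy)ethyl]-3-(TBDPS-oxymethyl)-6-oxo-7-[(phenylsulfonyl)methyl]oxepan-2-yl]prop-2-en-1-yl benzoate | CC(C)(C)[Si](C)(C)OCC[C@]1(CS(=O)(=O)c2ccccc2)O[C@@H]([C@@H](OC(=O)c2ccccc2)C=C)[C@@H](CO[Si](c2ccccc2)(c2ccccc2)C(C)(C)C)CCC1=O
F4 | step 15 | (2R)-2-(TBS-oxy)-2-[(2R,3R,7S)-7-[2-(TBS-oxy)ethyl]-3-(TBDPS-oxymethyl)-7-methyl-6-oxo-2,3,6,7-tetrahydrooxepin-2-yl]acetaldehyde | CC(C)(C)[Si](C)(C)OCC[C@]1(C)O[C@@H]([C@@H](O[Si](C)(C)C(C)(C)C)C=O)[C@@H](CO[Si](c2ccccc2)(c2ccccc2)C(C)(C)C)C=CC1=O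
F5 | step 15 | tert-butyl (4S)-4-(TBS-oxy)-3-hydroxy-2-methylidene-4-[(2R,3R,7S)-7-[2-(TBS-oxy)ethyl]-3-(TBDPS-oxymethyl)-7-methyl-6-oxo-2,3,6,7-tetrahydrooxepin-2-yl]butanoate (C3 epimers) | CC(C)(C)[Si](C)(C)OCC[C@]1(C)O[C@@H]([C@@H](O[Si](C)(C)C(C)(C)C)C(O)C(=C)C(=O)OC(C)(C)C)[C@@H](CO[Si](c2ccccc2)(c2ccccc2)C(C)(C)C)C=CC1=O
F6 | step 15 | tert-butyl (2Z,4S)-2-(bromomethyl)-4-(TBS-oxy)-4-[(2R,3R,7S)-7-[2-(TBS-oxy)ethyl]-3-(TBDPS-oxymethyl)-7-methyl-6-oxo-2,3,6,7-tetrahydrooxepin-2-yl]but-2-enoate | CC(C)(C)[Si](C)(C)OCC[C@]1(C)O[C@@H]([C@@H](O[Si](C)(C)C(C)(C)C)/C=C(\CBr)C(=O)OC(C)(C)C)[C@@H](CO[Si](c2ccccc2)(c2ccccc2)C(C)(C)C)C=CC1=O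
F7 | step 15 | tert-butyl (2Z,4S)-2-(bromomethyl)-4-(TBS-oxy)-4-[(2R,3R,7S)-7-(2-hydroxyethyl)-3-(TBDPS-oxymethyl)-7-methyl-6-oxo-2,3,6,7-tetrahydrooxepin-2-yl]but-2-enoate | OCC[C@]1(C)O[C@@H]([C@@H](O[Si](C)(C)C(C)(C)C)/C=C(\CBr)C(=O)OC(C)(C)C)[C@@H](CO[Si](c2ccccc2)(c2ccccc2)C(C)(C)C)C=CC1=O
F8 | step 16 | tert-butyl (2E,4S)-4-(TBS-oxy)-2-[(4,4,5,5-tetramethyl-1,3,2-dioxaborolan-2-yl)methyl]-4-[(2R,3R,7S)-3-(TBDPS-oxymethyl)-7-methyl-6-oxo-7-(2-oxoethyl)-2,3,6,7-tetrahydrooxepin-2-yl]but-2-enoate | O=CC[C@]1(C)O[C@@H]([C@@H](O[Si](C)(C)C(C)(C)C)/C=C(\CB2OC(C)(C)C(C)(C)O2)C(=O)OC(C)(C)C)[C@@H](CO[Si](c2ccccc2)(c2ccccc2)C(C)(C)C)C=CC1=O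
F9 | step 16 | O-(pinacolatoboryl) derivative of 26 at the C8 oxygen | C=C(C(=O)OC(C)(C)C)[C@@H]1[C@H](OB3OC(C)(C)C(C)(C)O3)C[C@]2(C)O[C@@H]([C@H]1O[Si](C)(C)C(C)(C)C)[C@@H](CO[Si](c1ccccc1)(c1ccccc1)C(C)(C)C)C=CC2=O
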